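**Plan**

- The last disconnection removes the benzyl group from O4'. Ring C is then opened at O1–C2, a cyclodehydration in reverse, which gives a 1-(2-hydroxyaryl)-3-arylpropane-1,3-dione.
- The diketone is cut at C2–C3 and at C1'–C2. C2 is bonded only to C3, O1 and C1' of ring B, so it is a lone carbonyl-level carbon. It can be supplied as carbon monoxide between the methyl group of a ring A 2-hydroxyacetophenone and the bromine-bearing carbon of a ring B aryl bromide.
- Forward, ring A is taken from 1,2,3,4-tetramethoxybenzene by formylation, Baeyer–Villiger oxidation to the phenol and C-acetylation at the one free position. Ring B comes from 4-bromo-2,6-dimethoxyphenol by O-benzylation.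
- The palladium-catalysed three-component carbonylation joins the chain C4–C3–C2–C1'. Ring C, the only ring made, then closes under acid, and hydrogenolysis frees the 4'-hydroxyl group.
- The target has no stereocentre and no configured double bond, so no stereochemistry has to be set.

Key step: step 5

Assumption: diketone 12 is drawn as the diketo tautomer although it should exist mainly as the hydrogen-bonded enol; 1,2,3,4-tetramethoxybenzene and 4-bromo-2,6-dimethoxyphenol are taken as purchasable.

**Route**

Step 1
Reactants: 1 1,2,3,4-tetramethoxybenzene
Product: 3 2,3,4,5-tetramethoxybenzaldehyde, via benzylidene iminium salt 2 (not isolated)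
Conditions: POCl3, DMF, 0 °C → 80 °C; then ice-water, rt
Reagents that add atoms: N,N-dimethylformamide (CN(C)C=O); water (O)
Why: Vilsmeier–Haack formylation, in which the chloroiminium electrophile should attack one of the two equivalent free positions of the symmetrical, electron-rich arene (para to one methoxy group and ortho to another), the iminium group of 2 deactivates the ring against a second substitution, and water hydrolyses 2 to the aldehyde.

Step 2
Reactants: 3 2,3,4,5-tetramethoxybenzaldehyde
Product: 5 2,3,4,5-tetramethoxyphenol, via aryl formate 4 (not isolated)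
Conditions: mCPBA, CH2Cl2, 0 °C → rt; then HCl (cat.), MeOH, rt
Reagents that add atoms: 3-chloroperoxybenzoic acid, mCPBA (O=C(OO)c1cccc(Cl)c1)
Why: Baeyer–Villiger (Dakin-type) oxidation, in which the electron-rich aryl group should migrate in preference to hydride in the Criegee adduct to give formate 4, which is methanolysed under mild acid so that the oxidation-prone phenol is never exposed to base and air together.

Step 3
Reactants: 5 2,3,4,5-tetramethoxyphenol
Product: 7 1-(2-hydroxy-3,4,5,6-tetramethoxyphenyl)ethanone, via difluoroboron chelate 6 (not isolated)
Conditions: AcOH, BF3·OEt2, 80 °C; then EtOH/H2O, reflux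
Reagents that add atoms: acetic acid (CC(=O)O)
Why: Friedel–Crafts C-acylation of a phenol with the BF3–acetic acid couple, in which the only unsubstituted ring carbon lies ortho to the hydroxyl group so the regiochemistry is fixed, and the ketone is withdrawn as the six-membered difluoroboron chelate 6, which is hydrolysed by hot aqueous ethanol.

Step 4
Reactants: 8 4-bromo-2,6-dimethoxyphenol; 9 benzyl bromide
Product: 10 2-benzyloxy-5-bromo-1,3-dimethoxybenzene
Conditions: K2CO3, DMF, 60 °C
Reagents that add atoms: none
Why: Williamson ether synthesis, in which the phenoxide formed with K2CO3 should displace bromide from the benzylic halide by SN2, the benzyl ether masking the acidic and nucleophilic ring B phenol during the carbonylation.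

Step 5
Reactants: 7 1-(2-hydroxy-3,4,5,6-tetramethoxyphenyl)ethanone; 10 2-benzyloxy-5-bromo-1,3-dimethoxybenzene; 11 carbon monoxide
Product: 12 1-(4-benzyloxy-3,5-dimethoxyphenyl)-3-(2-hydroxy-3,4,5,6-tetramethoxyphenyl)propane-1,3-dione
Conditions: Pd(OAc)2 (cat.), Xantphos (cat.), DBU, CO (5 bar), DMSO, 100 °C
Reagents that add atoms: none
Why: Zerovalent palladium, formed in the flask from Pd(OAc)2 and Xantphos, should add oxidatively to the C–Br bond of 10, CO should insert into the aryl–palladium bond (forming C1'–C2) to give an aroyl complex of divalent palladium, and the DBU-derived enolate of methyl ketone 7 should replace bromide on the metal so that reductive elimination forms C2–C3. Where the phenoxide of 7 captures the aroyl complex first, the resulting aryl ester should isomerise under DBU in hot DMSO by Baker–Venkataraman acyl transfer to the same diketone, so both paths end at 12. The closest known reaction type is the palladium-catalysed carbonylative alpha-arylation of methyl ketones with aryl bromides to 1,3-diketones, which is established for 2-hydroxyacetophenones as an entry to flavones. No ring closes and no stereocentre arises in this step. The selectivity needed is a single CO insertion followed by C-acylation rather than CO-free direct alpha-arylation or arrest at the O-acyl stage; CO pressure and the wide bite angle of Xantphos favour the aroyl complex and its reductive elimination, and the excess of DBU drives the acyl shift. The substrate pair leaves no regiochemical choice, since 7 has a single enolisable methyl group and 10 has neither an ortho substituent nor a free hydroxyl group.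

Step 6
Reactants: 12 1-(4-benzyloxy-3,5-dimethoxyphenyl)-3-(2-hydroxy-3,4,5,6-tetramethoxyphenyl)propane-1,3-dione
Product: 13 2-(4-benzyloxy-3,5-dimethoxyphenyl)-5,6,7,8-tetramethoxy-4H-chromen-4-one
Conditions: H2SO4 (cat.), AcOH, 80 °C
Reagents that add atoms: none
Why: Acid-catalysed cyclodehydration of a 1-(2-hydroxyaryl)-1,3-diketone, the closing stage of the Baker–Venkataraman flavone synthesis, in which the phenolic oxygen should add to the protonated aroyl carbonyl (C2) in a 6-exo-trig closure and the hemiketal should lose water to give the aromatic 4-pyranone ring C, catalytic H2SO4 in AcOH being mild enough to spare the methyl ethers, while any loss of the benzyl group would only deliver the target one step early.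

Step 7
Reactants: 13 2-(4-benzyloxy-3,5-dimethoxyphenyl)-5,6,7,8-tetramethoxy-4H-chromen-4-one
Product: 14 4'-hydroxy-3',5,5',6,7,8-hexamethoxyflavone
Conditions: H2 (1 atm), Pd/C (10 wt %), EtOAc/MeOH, rt
Reagents that add atoms: none
Why: Hydrogenolysis of a benzyl aryl ether over Pd/C, in which the benzylic C–O bond should be cleaved at room temperature under one atmosphere of hydrogen, conditions that methyl aryl ethers and the vinylogous-ester double bond C2–C3 of a flavone normally withstand when the reaction is stopped at full conversion.

**Compound list**

1 | 1,2,3,4-tetramethoxybenzene | COc1ccc(OC)c(OC)c1OC | starting material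
2 | N,N-dimethyl-1-(2,3,4,5-tetramethoxyphenyl)methaniminium chloride | COc1cc(C=[N+](C)C)c(OC)c(OC)c1OC.[Cl-] | intermediate
3 | 2,3,4,5-tetramethoxybenzaldehyde | COc1cc(C=O)c(OC)c(OC)c1OC | intermediate
4 | 2,3,4,5-tetramethoxyphenyl formate | COc1cc(OC=O)c(OC)c(OC)c1OC | intermediate
5 | 2,3,4,5-tetramethoxyphenol | COc1cc(O)c(OC)c(OC)c1OC | intermediate
6 | difluoroboron chelate of 1-(2-hydroxy-3,4,5,6-tetramethoxyphenyl)ethanone (BF2 bridging the phenolate and ketone oxygens in a six-membered ring) | CC1=[O+][B-](F)(F)Oc2c(OC)c(OC)c(OC)c(OC)c12 | intermediate
7 | 1-(2-hydroxy-3,4,5,6-tetramethoxyphenyl)ethanone | COc1c(O)c(C(C)=O)c(OC)c(OC)c1OC | intermediate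
8 | 4-bromo-2,6-dimethoxyphenol | COc1cc(Br)cc(OC)c1O | starting material
9 | benzyl bromide | BrCc1ccccc1 | starting material
10 | 2-benzyloxy-5-bromo-1,3-dimethoxybenzene | COc1cc(Br)cc(OC)c1OCc1ccccc1 | intermediate
11 | carbon monoxide | [C-]#[O+] | starting material
12 | 1-(4-benzyloxy-3,5-dimethoxyphenyl)-3-(2-hydroxy-3,4,5,6-tetramethoxyphenyl)propane-1,3-dione | COc1c(O)c(C(=O)CC(=O)c2cc(OC)c(OCc3ccccc3)c(OC)c2)c(OC)c(OC)c1OC | intermediate
13 | 2-(4-benzyloxy-3,5-dimethoxyphenyl)-5,6,7,8-tetramethoxy-4H-chromen-4-one | COc1cc(-c2cc(=O)c3c(OC)c(OC)c(OC)c(OC)c3o2)cc(OC)c1OCc1ccccc1 | intermediate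
14 | 4'-hydroxy-3',5,5',6,7,8-hexamethoxyflavone | COc1cc(-c2cc(=O)c3c(OC)c(OC)c(OC)c(OC)c3o2)cc(OC)c1O | target

**Step count and risks**

Total step count: 7 steps.
Longest linear sequence: 6 steps (steps 1, 2, 3, 5, 6, 7); step 4 prepares the ring B partner in parallel.

Steps most likely to fail:

Step 5. The carbonylation may stall because oxidative addition of the electron-rich bromide is slow at CO-saturated palladium. It may also stop at the O-aroyl ester, because the doubly ortho-substituted ketone enolises sluggishly, or drift toward CO-free arylation. The fallback reaches the same diketone by classical acyl transfer without palladium and sets out from bromide 10. Bromine–lithium exchange (n-BuLi, THF, −78 °C) followed by CO2 and acidic work-up should give 4-benzyloxy-3,5-dimethoxybenzoic acid F1. Esterification of phenol 7 with this acid (POCl3, pyridine, 0 °C → rt) should give 2-acetyl-3,4,5,6-tetramethoxyphenyl 4-benzyloxy-3,5-dimethoxybenzoate F2. Baker–Venkataraman rearrangement (KOH, pyridine, 50 °C) then comes back to the route at diketone 12.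

Step 3. The boron Lewis acid may cleave the methyl ether next to the newly formed, chelating carbonyl, or the reaction may stop at the O-acetate. The fallback introduces the acetyl group by directed ortho-metalation instead of electrophilic substitution and sets out from phenol 5. MOMCl and iPr2NEt (CH2Cl2, 0 °C → rt) should give 1-(methoxymethoxy)-2,3,4,5-tetramethoxybenzene F3. n-BuLi (THF, 0 °C) should lithiate the single ring C–H, which lies between the acetal oxygen and a methoxy group, and N-methoxy-N-methylacetamide should then deliver 1-[2-(methoxymethoxy)-3,4,5,6-tetramethoxyphenyl]ethanone F4. HCl in MeOH (rt) removes the acetal and comes back to the route at acetophenone 7.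

Step 2. The peracid may over-oxidise the very electron-rich ring to a quinone, or hydride migration may give the benzoic acid instead of the formate. The fallback installs the hydroxyl group without an oxidant and sets out from 1, so it bypasses steps 1 and 2. NBS (MeCN, rt) should give 1-bromo-2,3,4,5-tetramethoxybenzene F5. Palladium-catalysed hydroxylation of this bromide (Pd2(dba)3, tBuXPhos, KOH, dioxane/H2O, 100 °C) comes back to the route at phenol 5.

Further compounds
F1 | step 5 | 4-benzyloxy-3,5-dimethoxybenzoic acid | COc1cc(C(=O)O)cc(OC)c1OCc1ccccc1
F2 | step 5 | 2-acetyl-3,4,5,6-tetramethoxyphenyl 4-benzyloxy-3,5-dimethoxybenzoate | COc1cc(C(=O)Oc2c(OC)c(OC)c(OC)c(OC)c2C(C)=O)cc(OC)c1OCc1ccccc1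
F3 | step 3 | 1-(methoxymethoxy)-2,3,4,5-tetramethoxybenzene | COCOc1cc(OC)c(OC)c(OC)c1OC
F4 | step 3 | 1-[2-(methoxymethoxy)-3,4,5,6-tetramethoxyphenyl]ethanone | COCOc1c(C(C)=O)c(OC)c(OC)c(OC)c1OC
F5 | step 2 | 1-bromo-2,3,4,5-tetramethoxybenzene | COc1cc(Br)c(OC)c(OC)c1OC
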